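## Analysis of the target

The target 19 is a 2,3,4,5-tetrasubstituted tetrahydrofuran (ring atoms O1, C2, C3, C4, C5) with 3,4-dihydroxyphenyl groups on C2 and C5 and acetoxymethyl arms on C3 and C4. The configuration string places both aryl groups on one face and both CH2OAc arms on the other: 2,5-cis, 3,4-cis, 2,3-trans and 4,5-trans, i.e. (2R,3S,4R,5S). A mirror plane through O1 and the midpoint of C3–C4 makes the molecule meso, so no absolute control is needed and racemic intermediates converge on one achiral product. Only the relative configuration of four contiguous centres has to be right, and that is the hard part. The 3,4-cis arrangement of two neighbouring arms is not the thermodynamically preferred one, so it has to be enforced, while C2 and C5 must each end up trans to their neighbour and cis to each other across the oxygen. Sensitive groups are the two catechols (air oxidation, so masked as benzyl ethers until the last step), the two primary acetates (lost to hydride or alkoxide, so installed late) and the two ring benzylic C–O bonds, which para-oxygen substituents activate towards acid ionisation and over-hydrogenolysis. The strategy reads the O1–C5–C4 segment with the C4 arm as a ring-opened aryl vinyl epoxide (vinyl standing for CH2OAc after loss of one carbon) and the C2–C3 bond as the former C=C of an arylidene malonate. One ester carbon of that malonate becomes the C3 arm and the other is a removable activating group; both aryl-bearing carbons then come from one aldehyde, 1.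

## Retrosynthetic reasoning

19 to 18. The four phenolic oxygens are masked as benzyl ethers, so the last operation is a neutral hydrogenolysis that leaves the acetates alone and keeps the catechols away from every base, oxidant and hydride used earlier. The forward step must cleave four aryl benzyl ethers without cutting the ring bonds C2–O1 and C5–O1.

18 to 17 to 16. The two acetate ester bonds are cut to give meso diol 17, and 17 is traced to lactone 16, where the C3 arm is at the carboxyl level and tied by an ester bond to the C4 arm. The lactone is placed here because a five-membered lactone fused to a five-membered ring can only be cis, which fixes the 3,4-cis relationship. Forward, this is a hydride reduction and an acetylation.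

16 to 15. A second carboxyl carbon is put back on C3, the reverse of a demethoxycarbonylation. This costs one forward step but makes C3 a malonate carbon, which the ring construction needs. The C3 configuration need not be carried: protonation of the lactone enolate can only give the cis-fused bicycle, which puts the C3 arm trans to the C2 aryl.

15 to 13 to 11. The lactone C–O bond is opened to hydroxy diester 14, its CH2OH is taken back to the formyl group of aldehyde 13, and one carbon is added to reach the vinyl group of 11. Vinyl is the chosen mask because it is exactly what the ring-forming step leaves on C4. Forward, this is oxidative cleavage, reduction, and lactonisation onto whichever of the two C3 esters is cis.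

11 to 3 plus 8 (the key disconnection). O1–C2 is cut as a retro oxa-Michael addition to benzylidene malonate 3, and C3–C4 as a retro allylic alkylation, leading through zwitterion 9 to vinyl epoxide 8. These two cuts divide the ring into a three-atom O–C–C unit and a two-atom C=C unit, each one step from aldehyde 1. C5 arrives with its oxygen already attached, and both bonds form in polar steps of known stereochemical course. Cutting C2–C3 or the two aryl bonds instead would leave no single ring-closing event to tie C2 to C5. The forward reaction must set C4 trans to C5 and C2 cis to C5.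

3 to 1 plus 2; 8 to 1 plus 6; 6 to 4 plus 5. The C=C of 3 is cut by a retro-Knoevenagel condensation with dimethyl malonate 2. The epoxide C–C and C–O bonds of 8 are cut by a retro sulfonium ylide epoxidation, the ylide 7 coming from salt 6, which is the S-alkylation product of tetrahydrothiophene 4 and allyl bromide 5.

## Alternatives that were turned down

Alternative 1: Oxidative 8–8′ dimerisation. The disconnection cuts C3–C4 and both ring C–O bonds, giving two molecules of (E)-3-[3-(benzyloxy)-4-hydroxyphenyl]allyl acetate A1. Forward, laccase and O2 oxidise A1 to phenoxyl radicals that couple at C3–C4; water adds to one para-quinone methide carbon (O1–C2) and the new hydroxyl closes on the other (O1–C5), giving the 3-O,3′-O-dibenzyl ether A2 of the target, one hydrogenolysis from 19.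
- For: it is the shortest conceivable route, builds the ring and all four stereocentres in one aqueous operation, and a meso target suits a dimerisation.
- Against: the enzyme only generates the radicals, so the coupling site (8–8′ against 8–O–4′ and 8–5′) is undirected. The C3/C4 pairing is set in an unbiased radical–radical encounter with no preference for the unlike (meso) pairing the target needs. Each water or hydroxyl addition at C2 and C5 is facially uncontrolled. A2 still carries free phenols and remains a laccase substrate.
- Comparison: this alternative is clearly stronger on step count (about five steps against ten). The chosen route offers instead a named control element for every stereocentre and no need to separate one diastereomer from regio- and stereoisomers.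

Alternative 2: Carbene C–H insertion. The disconnection cuts C2–C3. Forward, Rh2(OAc)4 converts α-diazo lactone A3 into a carbene at C3 that inserts into the benzylic C–H bond of the arylmethyl ether, closing the tetrahydrofuran onto the lactone to give A4, which is the same compound as 16.
- For: the ether oxygen activates that C–H bond, the insertion runs through a five-membered transition state, cis fusion is automatic, and the endgame from A4 is the same three steps as here. It also avoids the one-carbon excision and the decarboxylation of the chosen route, which is a real advantage.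
- Against: A3 needs its own control of the C4/C5 relationship, an etherification of a hindered secondary benzylic alcohol beside a base-sensitive lactone, and diazo transfer onto an unactivated lactone, so it is no shorter than the seven steps to 16 here. In the key step, 1,2-hydride migration from C4 to the carbene competes, the electron-rich arenes invite aromatic cycloaddition, and the C2 configuration is set kinetically with no equilibration to correct it.
- Comparison: both routes reach the same lactone. The chosen one does so by joining two one-step derivatives of the same aldehyde in a step where C2 is set under reversible conditions.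

Alternative 3: Twofold decarboxylative arylation. The disconnection cuts both C–aryl bonds. Forward, meso diacid A5 (about four steps by a Diels–Alder, reduction, acetylation and alkene-cleavage sequence) and aryl bromide A6 react under Ir[dF(CF3)ppy]2(dtbbpy)PF6, NiCl2·glyme/4,4′-di-tert-butyl-2,2′-bipyridine and blue light. Both α-oxy acids are replaced by aryl groups to give A7, which is the same compound as 18.
- For: it is the shortest path to 18 (about five steps against nine), and the 3,4-cis arms with their acetates are in place from the start.
- Against: decarboxylation erases C2 and C5, and each is re-set at nickel under the influence of one neighbouring arm only, and this must succeed twice on the same molecule. The electron-rich A6 adds slowly to nickel. After the first coupling, the second must proceed next to an oxidisable benzylic α-oxy C–H bond, and incomplete coupling and protodecarboxylation give statistical mixtures.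
- Comparison: this alternative is stronger on step economy. The chosen strategy offers instead closed-shell steps only, and one ring closure in which C2 and C5 are correlated and reversibility corrects errors.

Key step: step 4

Assumption: the configuration string is read as the meso compound (2R,3S,4R,5S); every chiral intermediate is therefore made and used as a racemate and drawn as one enantiomer.

## Route

Step 1
Reactants: 1 3,4-bis(benzyloxy)benzaldehyde; 2 dimethyl malonate
Product: 3 dimethyl 2-[3,4-bis(benzyloxy)benzylidene]malonate
Conditions: piperidine (cat.), AcOH (cat.), toluene, reflux, Dean–Stark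
Reagents that add atoms: none
Why: Knoevenagel condensation driven by azeotropic removal of water; the symmetrical malonate leaves no alkene geometry to control.

Step 2
Reactants: 4 tetrahydrothiophene; 5 allyl bromide
Product: 6 1-allyltetrahydrothiophen-1-ium bromide
Conditions: acetone, rt
Reagents that add atoms: none
Why: SN2 S-alkylation of a nucleophilic sulfide by a reactive allylic bromide; the salt should crystallise from the medium.

Step 3
Reactants: 1 3,4-bis(benzyloxy)benzaldehyde; 6 1-allyltetrahydrothiophen-1-ium bromide
Product: 8 trans-2-[3,4-bis(benzyloxy)phenyl]-3-vinyloxirane (racemic; 2R*,3R*), via allylsulfonium ylide 7 (not isolated)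
Conditions: KOH (powdered), MeCN, 0 °C → rt; purification on Et3N-deactivated silica
Reagents that add atoms: none
Why: Sulfonium ylide (Corey–Chaykovsky-type) epoxidation; addition of the semi-stabilised allylide to the aldehyde is reversible, so the anti betaine that closes to the trans epoxide should predominate, and any cis isomer carried along is expected to enter the same π-allyl manifold in step 4.

Step 4
Reactants: 8 trans-2-[3,4-bis(benzyloxy)phenyl]-3-vinyloxirane; 3 dimethyl 2-[3,4-bis(benzyloxy)benzylidene]malonate
Product: 11 dimethyl 2,5-cis-2,5-bis[3,4-bis(benzyloxy)phenyl]-4-vinyltetrahydrofuran-3,3-dicarboxylate (vinyl trans to the C5 aryl; racemic; 2R*,4R*,5R*), via π-allylpalladium alkoxide zwitterion 9 (not isolated), via malonate carbanion adduct 10 (not isolated)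
Conditions: Pd2(dba)3·CHCl3 (2.5 mol %), PPh3 (12 mol %), THF, 40 °C
Reagents that add atoms: none
Why: Zerovalent palladium adds to the vinyl group of 8 anti to the allylic C4–O bond and ionises it with inversion to give zwitterion 9; its alkoxide adds to the β-carbon of 3 (O1–C2, oxa-Michael) to give carbanion 10, and the malonate carbon then attacks the near allyl terminus on the face opposite palladium (C3–C4), releasing the catalyst. This is the known palladium-catalysed [3+2] cycloaddition of vinyl epoxides with doubly activated alkenes through zwitterionic π-allyl intermediates. The one ring is closed in the allylic alkylation as a 5-exo-trig attack on the allyl unit with the vinyl group left outside the ring; attack at the far terminus would need a seven-membered ring and is not expected to compete. C5 is carried over unchanged from 8. C4 is controlled by the double inversion (ionisation, then outer-sphere attack), which amounts to net retention and turns the trans epoxide into the 4,5-trans product; π–σ–π exchange through the unsubstituted allyl terminus lets any mismatched complex cross over, and the less crowded transition state with vinyl and C5 aryl on opposite faces is again the trans one. C2 is controlled by the reversibility of the oxa-Michael step: the two epimers of 10 interconvert through 9 and 3, and the one that closes through an envelope with both aryl groups pseudo-equatorial should cyclise faster, which gives 2,5-cis. The step needs O-addition to 3 to outrun isomerisation of 9 by hydride loss; the two ester groups on the acceptor, a neutral medium free of Lewis acid and a modest excess of 8 are meant to secure this.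

Step 5
Reactants: 11 dimethyl 2,5-cis-2,5-bis[3,4-bis(benzyloxy)phenyl]-4-vinyltetrahydrofuran-3,3-dicarboxylate
Product: 13 dimethyl 2,5-cis-2,5-bis[3,4-bis(benzyloxy)phenyl]-4-formyltetrahydrofuran-3,3-dicarboxylate (formyl trans to the C5 aryl; racemic), via vicinal diol 12 (not isolated)
Conditions: OsO4 (2 mol %), NaIO4, 2,6-lutidine, dioxane/H2O 3:1, rt; used crude
Reagents that add atoms: osmium tetroxide, O=[Os](=O)(=O)=O (delivers the aldehyde oxygen; re-oxidised by sodium periodate, [Na+].[O-]I(=O)(=O)=O, which also cleaves the diol)
Why: Lemieux–Johnson oxidation of the only alkene; the lutidine buffer keeps the medium near neutral so the β-alkoxy aldehyde is not enolised, and the aryl benzyl ethers tolerate OsO4 and periodate. C4 is not touched.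

Step 6
Reactants: 13 dimethyl 2,5-cis-2,5-bis[3,4-bis(benzyloxy)phenyl]-4-formyltetrahydrofuran-3,3-dicarboxylate
Product: 15 methyl 4,6-bis[3,4-bis(benzyloxy)phenyl]-3-oxotetrahydro-1H,3H-furo[3,4-c]furan-3a-carboxylate (cis-fused lactone ester; aryl groups cis to each other on the convex face; racemic), via hydroxymethyl diester 14 (not isolated)
Conditions: NaBH4, THF/MeOH, 0 °C; then PPTS (cat.), toluene, 50 °C
Reagents that add atoms: none
Why: Borohydride reduces the aldehyde much faster than the esters, and the primary alcohol then lactonises (5-exo-trig acyl substitution) onto the one C3 ester that is cis to it; C3 becomes stereogenic with its configuration dictated by C4, and C4 is no longer epimerisable.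

Step 7
Reactants: 15 methyl 4,6-bis[3,4-bis(benzyloxy)phenyl]-3-oxotetrahydro-1H,3H-furo[3,4-c]furan-3a-carboxylate
Product: 16 4,6-bis[3,4-bis(benzyloxy)phenyl]tetrahydro-1H,3H-furo[3,4-c]furan-1-one (cis-fused; aryl groups on the convex face; racemic)
Conditions: LiCl, H2O (2 equiv), DMSO, 140 °C
Reagents that add atoms: none
Why: Krapcho demethoxycarbonylation: chloride attacks the methyl group of the malonate-type ester, the carboxylate loses CO2, and the lactone enolate is protonated on the convex face because only the cis-fused bicycle is accessible; this sets C3 cis to the C4 arm and trans to the C2 aryl. Opening of the ring by β-elimination of O1 from the enolate is the reverse of a 5-endo-trig closure and should be slow.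

Step 8
Reactants: 16 4,6-bis[3,4-bis(benzyloxy)phenyl]tetrahydro-1H,3H-furo[3,4-c]furan-1-one
Product: 17 meso-[(2R,3S,4R,5S)-2,5-bis[3,4-bis(benzyloxy)phenyl]tetrahydrofuran-3,4-diyl]dimethanol
Conditions: LiAlH4, THF, 0 °C → rt
Reagents that add atoms: none
Why: Hydride reduction of the lactone to the diol; aryl benzyl ethers and the cyclic ether are inert, no stereocentre is touched, and the product becomes meso.

Step 9
Reactants: 17 meso-[(2R,3S,4R,5S)-2,5-bis[3,4-bis(benzyloxy)phenyl]tetrahydrofuran-3,4-diyl]dimethanol
Product: 18 meso-[(2R,3S,4R,5S)-2,5-bis[3,4-bis(benzyloxy)phenyl]tetrahydrofuran-3,4-diyl]bis(methylene) diacetate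
Conditions: Ac2O, pyridine, DMAP (cat.), CH2Cl2, rt
Reagents that add atoms: acetic anhydride, CC(=O)OC(C)=O
Why: DMAP-catalysed acylation of two unhindered primary alcohols; no other nucleophilic group is present.

Step 10
Reactants: 18 meso-[(2R,3S,4R,5S)-2,5-bis[3,4-bis(benzyloxy)phenyl]tetrahydrofuran-3,4-diyl]bis(methylene) diacetate
Product: 19 meso-[(2R,3S,4R,5S)-2,5-bis(3,4-dihydroxyphenyl)tetrahydrofuran-3,4-diyl]bis(methylene) diacetate (target)
Conditions: H2 (1 atm), 10% Pd/C, EtOAc, rt; work-up with exclusion of air
Reagents that add atoms: none
Why: Catalytic hydrogenolysis of the four aryl benzyl ethers, which in a neutral aprotic solvent should cleave well before the ring dialkyl-type benzylic C–O bonds; the acetates are inert.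

## Compound list

1 | 3,4-bis(benzyloxy)benzaldehyde | O=Cc1ccc(OCc2ccccc2)c(OCc2ccccc2)c1 | starting material
2 | dimethyl malonate | COC(=O)CC(=O)OC | starting material
3 | dimethyl 2-[3,4-bis(benzyloxy)benzylidene]malonate | COC(=O)C(=Cc1ccc(OCc2ccccc2)c(OCc2ccccc2)c1)C(=O)OC | intermediate
4 | tetrahydrothiophene | C1CCSC1 | starting material
5 | allyl bromide | C=CCBr | starting material
6 | 1-allyltetrahydrothiophen-1-ium bromide | C=CC[S+]1CCCC1.[Br-] | intermediate
7 | allylsulfonium ylide of 6 (not isolated) | C=C[CH-][S+]1CCCC1 | intermediate
8 | trans-2-[3,4-bis(benzyloxy)phenyl]-3-vinyloxirane (racemic) | C=C[C@H]1O[C@@H]1c1ccc(OCc2ccccc2)c(OCc2ccccc2)c1 | intermediate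
9 | π-allylpalladium alkoxide zwitterion, drawn as the σ-allyl form with phosphine ligands omitted (not isolated) | [O-][C@H](c1ccc(OCc2ccccc2)c(OCc2ccccc2)c1)/C=C/C[Pd+] | intermediate
10 | oxa-Michael adduct of 9 and 3, malonate carbanion with π-allylpalladium, drawn as the σ-allyl form (not isolated) | COC(=O)[C-](C(=O)OC)[C@H](c1ccc(OCc2ccccc2)c(OCc2ccccc2)c1)O[C@H](c1ccc(OCc2ccccc2)c(OCc2ccccc2)c1)/C=C/C[Pd+] | intermediate
11 | dimethyl 2,5-cis-2,5-bis[3,4-bis(benzyloxy)phenyl]-4-vinyltetrahydrofuran-3,3-dicarboxylate, vinyl trans to the C5 aryl (racemic) | COC(=O)C1(C(=O)OC)[C@H](C=C)[C@@H](c2ccc(OCc3ccccc3)c(OCc3ccccc3)c2)O[C@H]1c1ccc(OCc2ccccc2)c(OCc2ccccc2)c1 | intermediate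
12 | dimethyl 2,5-cis-2,5-bis[3,4-bis(benzyloxy)phenyl]-4-(1,2-dihydroxyethyl)tetrahydrofuran-3,3-dicarboxylate, carbinol centre uncontrolled (not isolated) | COC(=O)C1(C(=O)OC)[C@H](C(O)CO)[C@@H](c2ccc(OCc3ccccc3)c(OCc3ccccc3)c2)O[C@H]1c1ccc(OCc2ccccc2)c(OCc2ccccc2)c1 | intermediate
13 | dimethyl 2,5-cis-2,5-bis[3,4-bis(benzyloxy)phenyl]-4-formyltetrahydrofuran-3,3-dicarboxylate, formyl trans to the C5 aryl (racemic) | COC(=O)C1(C(=O)OC)[C@H](C=O)[C@@H](c2ccc(OCc3ccccc3)c(OCc3ccccc3)c2)O[C@H]1c1ccc(OCc2ccccc2)c(OCc2ccccc2)c1 | intermediate
14 | dimethyl 2,5-cis-2,5-bis[3,4-bis(benzyloxy)phenyl]-4-(hydroxymethyl)tetrahydrofuran-3,3-dicarboxylate (not isolated) | COC(=O)C1(C(=O)OC)[C@H](CO)[C@@H](c2ccc(OCc3ccccc3)c(OCc3ccccc3)c2)O[C@H]1c1ccc(OCc2ccccc2)c(OCc2ccccc2)c1 | intermediate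
15 | methyl 4,6-bis[3,4-bis(benzyloxy)phenyl]-3-oxotetrahydro-1H,3H-furo[3,4-c]furan-3a-carboxylate, cis-fused, aryls cis on the convex face (racemic) | COC(=O)[C@@]12C(=O)OC[C@@H]1[C@@H](c1ccc(OCc3ccccc3)c(OCc3ccccc3)c1)O[C@H]2c1ccc(OCc2ccccc2)c(OCc2ccccc2)c1 | intermediate
16 | 4,6-bis[3,4-bis(benzyloxy)phenyl]tetrahydro-1H,3H-furo[3,4-c]furan-1-one, cis-fused, aryls cis on the convex face (racemic) | O=C1OC[C@@H]2[C@@H](c3ccc(OCc4ccccc4)c(OCc4ccccc4)c3)O[C@@H](c3ccc(OCc4ccccc4)c(OCc4ccccc4)c3)[C@H]12 | intermediate
17 | meso-[(2R,3S,4R,5S)-2,5-bis[3,4-bis(benzyloxy)phenyl]tetrahydrofuran-3,4-diyl]dimethanol | OC[C@@H]1[C@H](CO)[C@@H](c2ccc(OCc3ccccc3)c(OCc3ccccc3)c2)O[C@H]1c1ccc(OCc2ccccc2)c(OCc2ccccc2)c1 | intermediate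
18 | meso-[(2R,3S,4R,5S)-2,5-bis[3,4-bis(benzyloxy)phenyl]tetrahydrofuran-3,4-diyl]bis(methylene) diacetate | CC(=O)OC[C@@H]1[C@H](COC(C)=O)[C@@H](c2ccc(OCc3ccccc3)c(OCc3ccccc3)c2)O[C@H]1c1ccc(OCc2ccccc2)c(OCc2ccccc2)c1 | intermediate
19 | meso-[(2R,3S,4R,5S)-2,5-bis(3,4-dihydroxyphenyl)tetrahydrofuran-3,4-diyl]bis(methylene) diacetate | CC(=O)OC[C@@H]1[C@H](COC(C)=O)[C@@H](c2ccc(O)c(O)c2)O[C@H]1c1ccc(O)c(O)c1 | target

## Step count and least certain steps

Total step count: 10. Longest linear sequence: 9 steps (steps 2 to 10; step 1 is the one-step side branch).

Step 4 (key step). The most likely failure is slow capture of the alkoxide of 9 by the electron-rich, less electrophilic acceptor 3, so that isomerisation of the epoxide by hydride loss or oligomerisation takes over. The second is incomplete facial selection at C2. Fallback: build the same ring by a Lewis-acid cycloaddition of a donor–acceptor cyclopropane with aldehyde 1, which forms O1–C5 and C2–C3 instead. It sets out from 1 and comes back at 15 through 14.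
- Still–Gennari olefination of 1 (bis(2,2,2-trifluoroethyl) (methoxycarbonylmethyl)phosphonate, KN(SiMe3)2, 18-crown-6, THF, −78 °C) should give methyl (Z)-3-[3,4-bis(benzyloxy)phenyl]acrylate F1.
- i-Bu2AlH (CH2Cl2, −78 °C) gives (Z)-3-[3,4-bis(benzyloxy)phenyl]prop-2-en-1-ol F2, and Ac2O/pyridine gives its acetate, (Z)-3-[3,4-bis(benzyloxy)phenyl]allyl acetate F3.
- Rh2(OAc)4-catalysed cyclopropanation with dimethyl diazomalonate is stereospecific and gives dimethyl cis-2-(acetoxymethyl)-3-[3,4-bis(benzyloxy)phenyl]cyclopropane-1,1-dicarboxylate F4.
- With Sn(OTf)2 in CH2Cl2, the oxygen of 1 attacks the aryl-bearing cyclopropane carbon with inversion and the malonate closes on the aldehyde carbon. This should give dimethyl 2,5-cis-4-(acetoxymethyl)-2,5-bis[3,4-bis(benzyloxy)phenyl]tetrahydrofuran-3,3-dicarboxylate F5, with the arm trans to the C5 aryl because the cyclopropane is cis.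
- K2CO3 in MeOH removes the acetate to give 14, which lactonises to 15.

Step 3. The electron-rich benzylic epoxide may be lost during isolation through acid-promoted ring opening or rearrangement, and the trans preference of the ylide addition may be modest. Fallback: replace the epoxide by a bench-stable cyclic carbonate that ionises to the same zwitterion. It sets out from 1 and comes back at 11, entering the catalytic cycle at 9.
- Indium-mediated Barbier addition of 3-bromoprop-1-enyl acetate to 1 (THF/H2O) gives 1-[3,4-bis(benzyloxy)phenyl]-1-hydroxybut-3-en-2-yl acetate F6 as a diastereomer mixture.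
- K2CO3 in MeOH gives 1-[3,4-bis(benzyloxy)phenyl]but-3-ene-1,2-diol F7, and 1,1′-carbonyldiimidazole gives 4-[3,4-bis(benzyloxy)phenyl]-5-vinyl-1,3-dioxolan-2-one F8.
- Under the conditions of step 4, F8 loses its allylic C–O bond and then CO2 and reacts with 3 to give 11. Both diastereomers of F8 should serve, because the π-allyl faces exchange.

Step 5. Aldehyde 13 is a β-alkoxy aldehyde: enolisation towards C4 would cause epimerisation or elimination of O1 with ring opening, and osmylation next to the quaternary C3 may be slow. Fallback: ozonolysis with a direct hydride quench, from 11 to 15 through 14 without accumulating 13 (O3, CH2Cl2/MeOH, −78 °C, one equivalent judged by consumption of 11; then NaBH4 in the same flask, warming to 0 °C). No new compound is made.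

Step 7. At 140 °C the chloride may attack the lactone CH2–O carbon, and the hot lithium salt solution may ionise the activated benzylic ether bonds. Fallback: hydrolysis and thermal decarboxylation, from 15 back to 16. LiOH (THF/H2O) cleaves the methyl ester and opens the lactone; acidification recloses it to 4,6-bis[3,4-bis(benzyloxy)phenyl]-3-oxotetrahydro-1H,3H-furo[3,4-c]furan-3a-carboxylic acid F9. F9 loses CO2 on heating in toluene/pyridine at about 100 °C, with the same convex-face protonation.

Step 10. The ring C2–O1 and C5–O1 bonds may undergo hydrogenolysis once the para-hydroxyl groups are free, and the catechols may oxidise in air. Fallback: non-reductive debenzylation of 18 to 19 with BCl3 and pentamethylbenzene (CH2Cl2, −78 °C), where the arene traps the benzyl cations and acetates are tolerated. Reversible ionisation at C2 or C5 would reclose to the same configuration, since each aryl is already trans to its neighbour. No new compound is made.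

## Further compounds

F1 | step 4 | methyl (Z)-3-[3,4-bis(benzyloxy)phenyl]acrylate | COC(=O)/C=C\c1ccc(OCc2ccccc2)c(OCc2ccccc2)c1
F2 | step 4 | (Z)-3-[3,4-bis(benzyloxy)phenyl]prop-2-en-1-ol | OC/C=C\c1ccc(OCc2ccccc2)c(OCc2ccccc2)c1
F3 | step 4 | (Z)-3-[3,4-bis(benzyloxy)phenyl]allyl acetate | CC(=O)OC/C=C\c1ccc(OCc2ccccc2)c(OCc2ccccc2)c1
F4 | step 4 | dimethyl cis-2-(acetoxymethyl)-3-[3,4-bis(benzyloxy)phenyl]cyclopropane-1,1-dicarboxylate (racemic) | COC(=O)C1(C(=O)OC)[C@H](COC(C)=O)[C@@H]1c1ccc(OCc2ccccc2)c(OCc2ccccc2)c1
F5 | step 4 | dimethyl 2,5-cis-4-(acetoxymethyl)-2,5-bis[3,4-bis(benzyloxy)phenyl]tetrahydrofuran-3,3-dicarboxylate, arm trans to the C5 aryl (racemic) | COC(=O)C1(C(=O)OC)[C@H](COC(C)=O)[C@@H](c2ccc(OCc3ccccc3)c(OCc3ccccc3)c2)O[C@H]1c1ccc(OCc2ccccc2)c(OCc2ccccc2)c1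
F6 | step 3 | 1-[3,4-bis(benzyloxy)phenyl]-1-hydroxybut-3-en-2-yl acetate (diastereomer mixture, configuration not specified) | CC(=O)OC(C=C)C(O)c1ccc(OCc2ccccc2)c(OCc2ccccc2)c1
F7 | step 3 | 1-[3,4-bis(benzyloxy)phenyl]but-3-ene-1,2-diol (diastereomer mixture, configuration not specified) | OC(C=C)C(O)c1ccc(OCc2ccccc2)c(OCc2ccccc2)c1
F8 | step 3 | 4-[3,4-bis(benzyloxy)phenyl]-5-vinyl-1,3-dioxolan-2-one (diastereomer mixture, configuration not specified) | C=CC1OC(=O)OC1c1ccc(OCc2ccccc2)c(OCc2ccccc2)c1
F0 | step 5 | none | none
F9 | step 7 | 4,6-bis[3,4-bis(benzyloxy)phenyl]-3-oxotetrahydro-1H,3H-furo[3,4-c]furan-3a-carboxylic acid, cis-fused (racemic) | OC(=O)[C@@]12C(=O)OC[C@@H]1[C@@H](c1ccc(OCc3ccccc3)c(OCc3ccccc3)c1)O[C@H]2c1ccc(OCc2ccccc2)c(OCc2ccccc2)c1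
F0 | step 10 | none | none
A1 | alternative 1 | (E)-3-[3-(benzyloxy)-4-hydroxyphenyl]allyl acetate | CC(=O)OC/C=C/c1ccc(O)c(OCc2ccccc2)c1
A2 | alternative 1 | 3-O,3′-O-dibenzyl ether of the target (meso) | CC(=O)OC[C@@H]1[C@H](COC(C)=O)[C@@H](c2ccc(O)c(OCc3ccccc3)c2)O[C@H]1c1ccc(O)c(OCc2ccccc2)c1
A3 | alternative 2 | 4-{[3,4-bis(benzyloxy)phenyl][3,4-bis(benzyloxy)benzyloxy]methyl}-3-diazodihydrofuran-2(3H)-one (racemic) | [N-]=[N+]=C1C(=O)OC[C@@H]1[C@@H](c1ccc(OCc2ccccc2)c(OCc2ccccc2)c1)OCc1ccc(OCc2ccccc2)c(OCc2ccccc2)c1
A4 | alternative 2 | cis-fused 4,6-bis[3,4-bis(benzyloxy)phenyl]tetrahydro-1H,3H-furo[3,4-c]furan-1-one, aryls on the convex face (racemic; identical with 16) | O=C1OC[C@@H]2[C@@H](c3ccc(OCc4ccccc4)c(OCc4ccccc4)c3)O[C@@H](c3ccc(OCc4ccccc4)c(OCc4ccccc4)c3)[C@H]12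
A5 | alternative 3 | meso-(2R,3S,4R,5S)-3,4-bis(acetoxymethyl)tetrahydrofuran-2,5-dicarboxylic acid | CC(=O)OC[C@@H]1[C@H](COC(C)=O)[C@@H](C(=O)O)O[C@H]1C(=O)O
A6 | alternative 3 | 4-bromo-1,2-bis(benzyloxy)benzene | Brc1ccc(OCc2ccccc2)c(OCc2ccccc2)c1
A7 | alternative 3 | tetra-O-benzyl ether of the target (meso; identical with 18) | CC(=O)OC[C@@H]1[C@H](COC(C)=O)[C@@H](c2ccc(OCc3ccccc3)c(OCc3ccccc3)c2)O[C@H]1c1ccc(OCc2ccccc2)c(OCc2ccccc2)c1
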